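**Retrosynthetic overview**

- Feature: in ring C, C4 is a CH2 group held between the carbinol carbon C3 and C4a of the electron-rich, 1,3,5-trioxygenated ring A. This Ar–CH2–CH(OH) unit is what an arene leaves when it opens a terminal epoxide at its CH2 carbon, so ring C is closed last by making C4–C4a; rings A, B and the galloyl ring are bought as benzene rings.
- Cyclisation substrate: the ring A aryl ether (O1–C2) of a 1-aryl-2,3-epoxypropan-1-ol. It comes from a 3-aryloxy-1,2-diol by primary tosylation and base closure, and the diol from opening a (2R,3R)-3-arylglycidol at its benzylic carbon with a phloroglucinol mono-benzyl mono-silyl ether.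
- Stereochemistry: Sharpless epoxidation of the E-cinnamyl alcohol with the D-tartrate ester fixes C3 (R); the invertive phenol opening fixes C2 (S); together they give the 2,3-trans (2S,3R) series.
- Ring A differentiation: benzyl on the future O5, triisopropylsilyl on the future O7. The silyl ether steers the closure to C4a and is the only group removed before galloylation.
- End game: fluoride desilylation, phenoxide-selective 7-O-acylation with tri-O-benzylgalloyl chloride, hydrogenolysis of seven benzyl ethers.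

Key step: step 9

Assumption: 3,4,5-tris(benzyloxy)benzaldehyde and 3,4,5-tris(benzyloxy)benzoic acid are taken as catalogue compounds (both also follow from methyl gallate by benzylation and standard redox or saponification steps), and phloroglucinol is used anhydrous.

**Route**

Step 1
Reactants: 1 3,4,5-tris(benzyloxy)benzaldehyde; 2 triethyl phosphonoacetate
Product: 3 ethyl (E)-3-[3,4,5-tris(benzyloxy)phenyl]prop-2-enoate
Conditions: NaH, THF, 0 °C to rt
Reagents that add atoms: none
Why: Horner–Wadsworth–Emmons olefination of an aromatic aldehyde with the sodium salt of a stabilised phosphonate should give the E-configured cinnamate with high selectivity, and the benzyl ethers are inert to these conditions.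

Step 2
Reactants: 3 ethyl (E)-3-[3,4,5-tris(benzyloxy)phenyl]prop-2-enoate
Product: 4 (E)-3-[3,4,5-tris(benzyloxy)phenyl]prop-2-en-1-ol
Conditions: iBu2AlH (2.5 equiv), CH2Cl2, −78 °C to 0 °C; aq. potassium sodium tartrate work-up
Reagents that add atoms: none
Why: iBu2AlH reduces the conjugated ester by two hydride transfers at the carbonyl carbon (1,2-reduction) to the allylic alcohol without touching the alkene geometry or the benzyl ethers.

Step 3
Reactants: 4 (E)-3-[3,4,5-tris(benzyloxy)phenyl]prop-2-en-1-ol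
Product: 5 [(2R,3R)-3-[3,4,5-tris(benzyloxy)phenyl]oxiran-2-yl]methanol
Conditions: Ti(OiPr)4 (10 mol%), D-(−)-diisopropyl tartrate (12 mol%), tBuOOH (2 equiv, decane), 4 Å MS, CH2Cl2, −25 °C
Reagents that add atoms: tert-butyl hydroperoxide, CC(C)(C)OO
Why: Sharpless asymmetric epoxidation: the titanium–tartrate complex binds the allylic alcohol and tBuOOH and, with the D-(−)-tartrate ester, delivers oxygen to the alkene face that gives the (2R,3R)-epoxy alcohol, which fixes the absolute configuration of the future C3 and, through the stereospecific opening in step 6, of C2.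

Step 4
Reactants: 6 phloroglucinol
Product: 7 5-(benzyloxy)benzene-1,3-diol
Conditions: BnBr (1 equiv), 6 (3 equiv), K2CO3, DMF, 0 °C to rt
Reagents that add atoms: benzyl bromide, BrCc1ccccc1
Why: Williamson O-benzylation of one of three equivalent phenols, made selective for the mono-ether by keeping phloroglucinol in excess (the surplus is water-soluble and is washed out) and by using a dipolar aprotic solvent to favour O- over C-alkylation.

Step 5
Reactants: 7 5-(benzyloxy)benzene-1,3-diol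
Product: 8 3-(benzyloxy)-5-[(triisopropylsilyl)oxy]phenol
Conditions: TIPSCl (1.0 equiv), imidazole, DMF, 0 °C
Reagents that add atoms: triisopropylsilyl chloride, CC(C)[Si](Cl)(C(C)C)C(C)C
Why: Imidazole-promoted silyl ether formation on one of the two equivalent phenols of the symmetric diol, run with one equivalent of silyl chloride so that the mono-ether should be the main product and unreacted 7 and the bis-silyl ether can be separated and recycled.

Step 6
Reactants: 5 [(2R,3R)-3-[3,4,5-tris(benzyloxy)phenyl]oxiran-2-yl]methanol; 8 3-(benzyloxy)-5-[(triisopropylsilyl)oxy]phenol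
Product: 9 (2R,3S)-3-{3-(benzyloxy)-5-[(triisopropylsilyl)oxy]phenoxy}-3-[3,4,5-tris(benzyloxy)phenyl]propane-1,2-diol
Conditions: Ti(OiPr)4 (1.5 equiv), 8 (2 equiv), CH2Cl2, rt to 40 °C; aq. potassium sodium tartrate work-up
Reagents that add atoms: none
Why: Ti(OiPr)4-mediated opening of a 2,3-epoxy alcohol: the epoxy alcohol binds titanium as a chelating alkoxide, which activates the benzylic C3–O bond, and the phenol oxygen attacks C3 from the rear in an SN2 sense, so that C3 inverts to S and C2 keeps its R configuration, while the neutral medium leaves the aryl silyl ether intact.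

Step 7
Reactants: 9 (2R,3S)-3-{3-(benzyloxy)-5-[(triisopropylsilyl)oxy]phenoxy}-3-[3,4,5-tris(benzyloxy)phenyl]propane-1,2-diol
Product: 10 (2R,3S)-3-{3-(benzyloxy)-5-[(triisopropylsilyl)oxy]phenoxy}-2-hydroxy-3-[3,4,5-tris(benzyloxy)phenyl]propyl 4-methylbenzenesulfonate
Conditions: TsCl (1.05 equiv), Et3N, Bu2SnO (2 mol%), CH2Cl2, 0 °C to rt
Reagents that add atoms: p-toluenesulfonyl chloride, Cc1ccc(S(=O)(=O)Cl)cc1
Why: Bu2SnO-catalysed sulfonylation of a 1,2-diol proceeds through a stannylene acetal that makes the primary oxygen the more nucleophilic one, so that only the CH2OH group is tosylated and no stereocentre is involved.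

Step 8
Reactants: 10 (2R,3S)-3-{3-(benzyloxy)-5-[(triisopropylsilyl)oxy]phenoxy}-2-hydroxy-3-[3,4,5-tris(benzyloxy)phenyl]propyl 4-methylbenzenesulfonate
Product: 11 (2R)-2-[(S)-{3-(benzyloxy)-5-[(triisopropylsilyl)oxy]phenoxy}[3,4,5-tris(benzyloxy)phenyl]methyl]oxirane
Conditions: NaH, THF, 0 °C
Reagents that add atoms: none
Why: Intramolecular Williamson reaction (3-exo-tet) in which the secondary alkoxide displaces the primary tosylate, which closes the terminal epoxide with retention at the oxygen-bearing carbon, and the aprotic hydride base avoids cleavage of the aryl silyl ether.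

Step 9
Reactants: 11 (2R)-2-[(S)-{3-(benzyloxy)-5-[(triisopropylsilyl)oxy]phenoxy}[3,4,5-tris(benzyloxy)phenyl]methyl]oxirane
Product: 12 (2S,3R)-5-(benzyloxy)-7-[(triisopropylsilyl)oxy]-2-[3,4,5-tris(benzyloxy)phenyl]-3,4-dihydro-2H-chromen-3-ol
Conditions: AuCl3 (5 mol%), AgOTf (15 mol%), 4 Å MS, ClCH2CH2Cl (0.02 M), 0 °C to rt
Reagents that add atoms: none
Why: Cationic trivalent gold formed from AuCl3 and AgOTf coordinates the epoxide oxygen, the ring A carbon lying between the ether oxygen and the benzyloxy group attacks the CH2 carbon of the epoxide, and the Wheland intermediate loses a proton so that the former epoxide oxygen is released as the C3 hydroxyl. The closest known reaction is the gold- or Lewis-acid-catalysed intramolecular Friedel–Crafts cycloalkylation of aryl glycidyl ethers to chroman-3-ols. Ring C closes in the 6-endo mode (both epoxide carbons end up in the ring), preferred over 5-exo closure because the CH2 terminus is unhindered and the internal carbon is deactivated towards positive charge by the neighbouring aryloxy-bearing carbon. No stereocentre is created: the new bond forms at a CH2 group, so C2 (S, from the invertive opening in step 6) and C3 (R, from the epoxidation in step 3) pass through unchanged and give the 2,3-trans chroman. The selectivity the step needs is regiochemical, C4a instead of the other ortho carbon of ring A; the bulky triisopropylsilyl ether screens the carbon next to it, and a silyloxy group on C5 would be pressed against C4, so closure should occur beside the slim benzyloxy group, which places OBn on C5 and OTIPS on C7. High dilution and molecular sieves are used to hold back intermolecular opening and protic ionisation of the benzylic C2–O1 ether.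

Step 10
Reactants: 12 (2S,3R)-5-(benzyloxy)-7-[(triisopropylsilyl)oxy]-2-[3,4,5-tris(benzyloxy)phenyl]-3,4-dihydro-2H-chromen-3-ol
Product: 13 (2S,3R)-5-(benzyloxy)-2-[3,4,5-tris(benzyloxy)phenyl]-3,4-dihydro-2H-chromene-3,7-diol
Conditions: Bu4NF (1.1 equiv), AcOH (1.1 equiv), THF, 0 °C
Reagents that add atoms: none
Why: Fluoride-induced cleavage of the aryl silyl ether, driven by the strong Si–F bond and the good phenoxide leaving group and buffered with acetic acid so that the electron-rich phenoxide is protonated at once, leaves the benzyl ethers and the secondary alcohol untouched.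

Step 11
Reactants: 14 3,4,5-tris(benzyloxy)benzoic acid
Product: 15 3,4,5-tris(benzyloxy)benzoyl chloride
Conditions: (COCl)2 (1.5 equiv), DMF (cat.), CH2Cl2, 0 °C to rt; evaporate
Reagents that add atoms: oxalyl chloride, O=C(Cl)C(=O)Cl
Why: Conversion of the carboxylic acid into the acid chloride with oxalyl chloride under dimethylformamide catalysis (chloroiminium activation) gives only gaseous by-products, so that the chloride can be used after evaporation.

Step 12
Reactants: 13 (2S,3R)-5-(benzyloxy)-2-[3,4,5-tris(benzyloxy)phenyl]-3,4-dihydro-2H-chromene-3,7-diol; 15 3,4,5-tris(benzyloxy)benzoyl chloride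
Product: 16 (2S,3R)-5-(benzyloxy)-3-hydroxy-2-[3,4,5-tris(benzyloxy)phenyl]-3,4-dihydro-2H-chromen-7-yl 3,4,5-tris(benzyloxy)benzoate
Conditions: 15 (1.05 equiv), K2CO3 (1.5 equiv), acetone, 0 °C
Reagents that add atoms: none
Why: Phenoxide-selective acylation under Schotten–Baumann-type conditions: carbonate ionises only the single free phenol, whose anion is acylated by the acid chloride, whereas the un-ionised secondary C3 alcohol should not compete in the absence of an acyl-transfer catalyst.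

Step 13
Reactants: 16 (2S,3R)-5-(benzyloxy)-3-hydroxy-2-[3,4,5-tris(benzyloxy)phenyl]-3,4-dihydro-2H-chromen-7-yl 3,4,5-tris(benzyloxy)benzoate
Product: 17 (2S,3R)-3,5-dihydroxy-2-(3,4,5-trihydroxyphenyl)-3,4-dihydro-2H-chromen-7-yl 3,4,5-trihydroxybenzoate
Conditions: H2 (1 atm), Pd(OH)2/C, THF–MeOH (1:1), rt
Reagents that add atoms: none
Why: Heterogeneous palladium-catalysed hydrogenolysis cleaves all seven benzyl aryl ethers to toluene, while the aryl gallate ester and the pyran ring of benzylated flavan-3-ols are known to survive these neutral conditions and no stereocentre is affected.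

**Compound list**

1 | 3,4,5-tris(benzyloxy)benzaldehyde | O=Cc1cc(OCc2ccccc2)c(OCc2ccccc2)c(OCc2ccccc2)c1 | starting material
2 | triethyl phosphonoacetate | CCOC(=O)CP(=O)(OCC)OCC | starting material
3 | ethyl (E)-3-[3,4,5-tris(benzyloxy)phenyl]prop-2-enoate | CCOC(=O)/C=C/c1cc(OCc2ccccc2)c(OCc2ccccc2)c(OCc2ccccc2)c1 | intermediate
4 | (E)-3-[3,4,5-tris(benzyloxy)phenyl]prop-2-en-1-ol | OC/C=C/c1cc(OCc2ccccc2)c(OCc2ccccc2)c(OCc2ccccc2)c1 | intermediate
5 | [(2R,3R)-3-[3,4,5-tris(benzyloxy)phenyl]oxiran-2-yl]methanol | OC[C@H]1O[C@@H]1c1cc(OCc2ccccc2)c(OCc2ccccc2)c(OCc2ccccc2)c1 | intermediate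
6 | phloroglucinol | Oc1cc(O)cc(O)c1 | starting material
7 | 5-(benzyloxy)benzene-1,3-diol | Oc1cc(O)cc(OCc2ccccc2)c1 | intermediate
8 | 3-(benzyloxy)-5-[(triisopropylsilyl)oxy]phenol | CC(C)[Si](Oc1cc(O)cc(OCc2ccccc2)c1)(C(C)C)C(C)C | intermediate
9 | (2R,3S)-3-{3-(benzyloxy)-5-[(triisopropylsilyl)oxy]phenoxy}-3-[3,4,5-tris(benzyloxy)phenyl]propane-1,2-diol | CC(C)[Si](Oc1cc(OCc2ccccc2)cc(O[C@@H](c2cc(OCc3ccccc3)c(OCc3ccccc3)c(OCc3ccccc3)c2)[C@H](O)CO)c1)(C(C)C)C(C)C | intermediate
10 | (2R,3S)-3-{3-(benzyloxy)-5-[(triisopropylsilyl)oxy]phenoxy}-2-hydroxy-3-[3,4,5-tris(benzyloxy)phenyl]propyl 4-methylbenzenesulfonate | CC(C)[Si](Oc1cc(OCc2ccccc2)cc(O[C@@H](c2cc(OCc3ccccc3)c(OCc3ccccc3)c(OCc3ccccc3)c2)[C@H](O)COS(=O)(=O)c2ccc(C)cc2)c1)(C(C)C)C(C)C | intermediate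
11 | (2R)-2-[(S)-{3-(benzyloxy)-5-[(triisopropylsilyl)oxy]phenoxy}[3,4,5-tris(benzyloxy)phenyl]methyl]oxirane | CC(C)[Si](Oc1cc(OCc2ccccc2)cc(O[C@@H](c2cc(OCc3ccccc3)c(OCc3ccccc3)c(OCc3ccccc3)c2)[C@H]2CO2)c1)(C(C)C)C(C)C | intermediate
12 | (2S,3R)-5-(benzyloxy)-7-[(triisopropylsilyl)oxy]-2-[3,4,5-tris(benzyloxy)phenyl]-3,4-dihydro-2H-chromen-3-ol | CC(C)[Si](Oc1cc(OCc2ccccc2)c2c(c1)O[C@@H](c1cc(OCc3ccccc3)c(OCc3ccccc3)c(OCc3ccccc3)c1)[C@H](O)C2)(C(C)C)C(C)C | intermediate
13 | (2S,3R)-5-(benzyloxy)-2-[3,4,5-tris(benzyloxy)phenyl]-3,4-dihydro-2H-chromene-3,7-diol | Oc1cc(OCc2ccccc2)c2c(c1)O[C@@H](c1cc(OCc3ccccc3)c(OCc3ccccc3)c(OCc3ccccc3)c1)[C@H](O)C2 | intermediate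
14 | 3,4,5-tris(benzyloxy)benzoic acid | OC(=O)c1cc(OCc2ccccc2)c(OCc2ccccc2)c(OCc2ccccc2)c1 | starting material
15 | 3,4,5-tris(benzyloxy)benzoyl chloride | O=C(Cl)c1cc(OCc2ccccc2)c(OCc2ccccc2)c(OCc2ccccc2)c1 | intermediate
16 | (2S,3R)-5-(benzyloxy)-3-hydroxy-2-[3,4,5-tris(benzyloxy)phenyl]-3,4-dihydro-2H-chromen-7-yl 3,4,5-tris(benzyloxy)benzoate | O=C(Oc1cc(OCc2ccccc2)c2c(c1)O[C@@H](c1cc(OCc3ccccc3)c(OCc3ccccc3)c(OCc3ccccc3)c1)[C@H](O)C2)c1cc(OCc2ccccc2)c(OCc2ccccc2)c(OCc2ccccc2)c1 | intermediate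
17 | (2S,3R)-3,5-dihydroxy-2-(3,4,5-trihydroxyphenyl)-3,4-dihydro-2H-chromen-7-yl 3,4,5-trihydroxybenzoate | O=C(Oc1cc(O)c2c(c1)O[C@@H](c1cc(O)c(O)c(O)c1)[C@H](O)C2)c1cc(O)c(O)c(O)c1 | target

**Step count**

Total steps: 13. Longest linear sequence: 10 steps (steps 1, 2, 3, 6, 7, 8, 9, 10, 12, 13).

**Steps most likely to fail, with fallbacks**

1. Step 9 (closure of ring C).
   - What may go wrong: the other ortho carbon of ring A (between the ether oxygen and the silyloxy group) may take part in the closure if the silyl ether screens it less than expected. That would leave the silyl ether on C5 and the benzyl ether on C7. Acid-induced ionisation of the benzylic C2–O1 ether could also erode the C2 configuration.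
   - Fallback: block that carbon with bromine so that only C4a can react. It sets out from 7 (with 5 as coupling partner) and comes back to the route at 17.
   - Ring A: 7 is converted with MOMCl and iPr2NEt into 1-(benzyloxy)-3,5-bis(methoxymethoxy)benzene F1. Directed ortho-lithiation between the two acetal ethers (n-BuLi, THF, 0 °C) and quenching with CBr4 should give 5-(benzyloxy)-2-bromo-1,3-bis(methoxymethoxy)benzene F2. HCl in MeOH then frees 5-(benzyloxy)-2-bromobenzene-1,3-diol F3, in which bromine sits between two equivalent hydroxyls, so no regiochemical question arises. Mono-silylation as in step 5 gives 5-(benzyloxy)-2-bromo-3-[(triisopropylsilyl)oxy]phenol F4.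
   - Coupling and closure: opening of 5 by F4 under the conditions of step 6 gives (2R,3S)-3-{5-(benzyloxy)-2-bromo-3-[(triisopropylsilyl)oxy]phenoxy}-3-[3,4,5-tris(benzyloxy)phenyl]propane-1,2-diol F5. Tosylation as in step 7 gives (2R,3S)-3-{5-(benzyloxy)-2-bromo-3-[(triisopropylsilyl)oxy]phenoxy}-2-hydroxy-3-[3,4,5-tris(benzyloxy)phenyl]propyl 4-methylbenzenesulfonate F6. NaH closure gives (2R)-2-[(S)-{5-(benzyloxy)-2-bromo-3-[(triisopropylsilyl)oxy]phenoxy}[3,4,5-tris(benzyloxy)phenyl]methyl]oxirane F7. The AuCl3/AgOTf cyclisation, now with a single free ortho carbon, should give (2S,3R)-5-(benzyloxy)-8-bromo-7-[(triisopropylsilyl)oxy]-2-[3,4,5-tris(benzyloxy)phenyl]-3,4-dihydro-2H-chromen-3-ol F8.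
   - End game: Bu4NF/AcOH gives (2S,3R)-5-(benzyloxy)-8-bromo-2-[3,4,5-tris(benzyloxy)phenyl]-3,4-dihydro-2H-chromene-3,7-diol F9. Acylation with 15 as in step 12 gives (2S,3R)-5-(benzyloxy)-8-bromo-3-hydroxy-2-[3,4,5-tris(benzyloxy)phenyl]-3,4-dihydro-2H-chromen-7-yl 3,4,5-tris(benzyloxy)benzoate F10. Hydrogenolysis (H2, Pd(OH)2/C, Et3N, THF–MeOH) should cleave the C–Br bond together with the benzyl ethers and give 17.

2. Step 6 (phenol opening of the epoxy alcohol).
   - What may go wrong: the Lewis-acid-activated benzylic epoxide may alkylate the electron-rich ring A at carbon instead of at oxygen, partial ionisation at C3 may erode the inversion, or isopropoxide may be transferred.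
   - Fallback: an anionic opening without Lewis acid. It sets out from 5 and 7 and comes back at 9.
   - 5 is opened by the mono-caesium salt of the symmetric diol 7 (7 in threefold excess, Cs2CO3, DMF, 60 °C), an SN2 attack at the benzylic carbon that should give (2R,3S)-3-[3-(benzyloxy)-5-hydroxyphenoxy]-3-[3,4,5-tris(benzyloxy)phenyl]propane-1,2-diol F11.
   - The phenol alone is then silylated through its phenoxide (NaH, 1 equiv, THF, 0 °C, then TIPSCl) to give 9. This variant also makes step 5 unnecessary.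

3. Step 12 (7-O-acylation).
   - What may go wrong: acyl transfer to the C3 hydroxyl or double acylation if the discrimination between phenoxide and secondary alcohol is incomplete.
   - Fallback: mask the C3 hydroxyl before the phenol is unveiled. It sets out from 12 and comes back at 17.
   - 12 is treated with CbzCl, pyridine and DMAP to give benzyl (2S,3R)-5-(benzyloxy)-7-[(triisopropylsilyl)oxy]-2-[3,4,5-tris(benzyloxy)phenyl]-3,4-dihydro-2H-chromen-3-yl carbonate F12.
   - Bu4NF/AcOH then gives benzyl (2S,3R)-5-(benzyloxy)-7-hydroxy-2-[3,4,5-tris(benzyloxy)phenyl]-3,4-dihydro-2H-chromen-3-yl carbonate F13.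
   - Acylation with 15 (Et3N, DMAP, CH2Cl2) gives (2S,3R)-5-(benzyloxy)-3-{[(benzyloxy)carbonyl]oxy}-2-[3,4,5-tris(benzyloxy)phenyl]-3,4-dihydro-2H-chromen-7-yl 3,4,5-tris(benzyloxy)benzoate F14.
   - Hydrogenolysis as in step 13 removes the benzyl carbonate along with the benzyl ethers and gives 17.

Further compounds
F1 | step 9 | 1-(benzyloxy)-3,5-bis(methoxymethoxy)benzene | COCOc1cc(OCOC)cc(OCc2ccccc2)c1
F2 | step 9 | 5-(benzyloxy)-2-bromo-1,3-bis(methoxymethoxy)benzene | COCOc1cc(OCc2ccccc2)cc(OCOC)c1Br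
F3 | step 9 | 5-(benzyloxy)-2-bromobenzene-1,3-diol | Oc1cc(OCc2ccccc2)cc(O)c1Br
F4 | step 9 | 5-(benzyloxy)-2-bromo-3-[(triisopropylsilyl)oxy]phenol | CC(C)[Si](Oc1cc(OCc2ccccc2)cc(O)c1Br)(C(C)C)C(C)C
F5 | step 9 | (2R,3S)-3-{5-(benzyloxy)-2-bromo-3-[(triisopropylsilyl)oxy]phenoxy}-3-[3,4,5-tris(benzyloxy)phenyl]propane-1,2-diol | CC(C)[Si](Oc1cc(OCc2ccccc2)cc(O[C@@H](c2cc(OCc3ccccc3)c(OCc3ccccc3)c(OCc3ccccc3)c2)[C@H](O)CO)c1Br)(C(C)C)C(C)C
F6 | step 9 | (2R,3S)-3-{5-(benzyloxy)-2-bromo-3-[(triisopropylsilyl)oxy]phenoxy}-2-hydroxy-3-[3,4,5-tris(benzyloxy)phenyl]propyl 4-methylbenzenesulfonate | CC(C)[Si](Oc1cc(OCc2ccccc2)cc(O[C@@H](c2cc(OCc3ccccc3)c(OCc3ccccc3)c(OCc3ccccc3)c2)[C@H](O)COS(=O)(=O)c2ccc(C)cc2)c1Br)(C(C)C)C(C)C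
F7 | step 9 | (2R)-2-[(S)-{5-(benzyloxy)-2-bromo-3-[(triisopropylsilyl)oxy]phenoxy}[3,4,5-tris(benzyloxy)phenyl]methyl]oxirane | CC(C)[Si](Oc1cc(OCc2ccccc2)cc(O[C@@H](c2cc(OCc3ccccc3)c(OCc3ccccc3)c(OCc3ccccc3)c2)[C@H]2CO2)c1Br)(C(C)C)C(C)C
F8 | step 9 | (2S,3R)-5-(benzyloxy)-8-bromo-7-[(triisopropylsilyl)oxy]-2-[3,4,5-tris(benzyloxy)phenyl]-3,4-dihydro-2H-chromen-3-ol | CC(C)[Si](Oc1cc(OCc2ccccc2)c2c(c1Br)O[C@@H](c1cc(OCc3ccccc3)c(OCc3ccccc3)c(OCc3ccccc3)c1)[C@H](O)C2)(C(C)C)C(C)C
F9 | step 9 | (2S,3R)-5-(benzyloxy)-8-bromo-2-[3,4,5-tris(benzyloxy)phenyl]-3,4-dihydro-2H-chromene-3,7-diol | Oc1cc(OCc2ccccc2)c2c(c1Br)O[C@@H](c1cc(OCc3ccccc3)c(OCc3ccccc3)c(OCc3ccccc3)c1)[C@H](O)C2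
F10 | step 9 | (2S,3R)-5-(benzyloxy)-8-bromo-3-hydroxy-2-[3,4,5-tris(benzyloxy)phenyl]-3,4-dihydro-2H-chromen-7-yl 3,4,5-tris(benzyloxy)benzoate | O=C(Oc1cc(OCc2ccccc2)c2c(c1Br)O[C@@H](c1cc(OCc3ccccc3)c(OCc3ccccc3)c(OCc3ccccc3)c1)[C@H](O)C2)c1cc(OCc2ccccc2)c(OCc2ccccc2)c(OCc2ccccc2)c1
F11 | step 6 | (2R,3S)-3-[3-(benzyloxy)-5-hydroxyphenoxy]-3-[3,4,5-tris(benzyloxy)phenyl]propane-1,2-diol | Oc1cc(OCc2ccccc2)cc(O[C@@H](c2cc(OCc3ccccc3)c(OCc3ccccc3)c(OCc3ccccc3)c2)[C@H](O)CO)c1
F12 | step 12 | benzyl (2S,3R)-5-(benzyloxy)-7-[(triisopropylsilyl)oxy]-2-[3,4,5-tris(benzyloxy)phenyl]-3,4-dihydro-2H-chromen-3-yl carbonate | CC(C)[Si](Oc1cc(OCc2ccccc2)c2c(c1)O[C@@H](c1cc(OCc3ccccc3)c(OCc3ccccc3)c(OCc3ccccc3)c1)[C@H](OC(=O)OCc1ccccc1)C2)(C(C)C)C(C)C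
F13 | step 12 | benzyl (2S,3R)-5-(benzyloxy)-7-hydroxy-2-[3,4,5-tris(benzyloxy)phenyl]-3,4-dihydro-2H-chromen-3-yl carbonate | Oc1cc(OCc2ccccc2)c2c(c1)O[C@@H](c1cc(OCc3ccccc3)c(OCc3ccccc3)c(OCc3ccccc3)c1)[C@H](OC(=O)OCc1ccccc1)C2
F14 | step 12 | (2S,3R)-5-(benzyloxy)-3-{[(benzyloxy)carbonyl]oxy}-2-[3,4,5-tris(benzyloxy)phenyl]-3,4-dihydro-2H-chromen-7-yl 3,4,5-tris(benzyloxy)benzoate | O=C(Oc1cc(OCc2ccccc2)c2c(c1)O[C@@H](c1cc(OCc3ccccc3)c(OCc3ccccc3)c(OCc3ccccc3)c1)[C@H](OC(=O)OCc1ccccc1)C2)c1cc(OCc2ccccc2)c(OCc2ccccc2)c(OCc2ccccc2)c1
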